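**Retrosynthetic overview**
- The six benzyl ethers come off last. Before that, the whole carbon skeleton is assembled in one convergent, redox-neutral palladium-catalysed [3+2] annulation.
- Key disconnection: the five-membered ring of the indane is cut at C1–C2 and at C3–C3a. This gives a Z-alkenyl triflate (guaiacyl–CH=C(OTf)–ring A) and an E-2-hydroxystilbene (2,4-dioxygenated ring–CH=CH–3,5-dioxygenated ring).
- Enabling feature: the free hydroxyl at C2' of the aryl ring on C3 lets a benzylic C3–palladium bond collapse to an ortho-quinone methide. C3a of ring A is ortho to the oxygen at C4 and para to the oxygen at C6, and it sits where it can close a five-membered ring on C3.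
- The alkenyl triflate comes from a benzyl aryl ketone (ketone α-arylation, then triflation of the Z-enolate). The stilbene comes from a Horner–Wadsworth–Emmons olefination.
- Ring order: the four benzene rings are bought. The five-membered ring is the only ring formed, and it forms in the key step.

Key step: step 6

Assumption: one enantiomer of the pyridine-oxazoline ligand is taken to give the 2S,3S series, and the route is written for it.

Step 1
Reactants: 1 4-bromo-2-methoxyphenol
Product: 2 1-(benzyloxy)-4-bromo-2-methoxybenzene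
Conditions: BnBr, K2CO3, acetone, reflux
Reagents that add atoms: benzyl bromide, BrCc1ccccc1
Why: Williamson ether synthesis on the only acidic hydroxyl, with no stereocentre involved.

Step 2
Reactants: 2 1-(benzyloxy)-4-bromo-2-methoxybenzene; 3 1-[3,5-bis(benzyloxy)phenyl]ethan-1-one
Product: 4 1-[3,5-bis(benzyloxy)phenyl]-2-[4-(benzyloxy)-3-methoxyphenyl]ethan-1-one
Conditions: Pd2(dba)3 (cat.), XPhos (cat.), NaOtBu, toluene, 80 °C
Reagents that add atoms: none
Why: Palladium-catalysed α-arylation of an aryl methyl ketone enolate, which should stop at monoarylation because the more acidic product is stored as its enolate, while benzyl and methyl ethers are inert.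

Step 3
Reactants: 4 1-[3,5-bis(benzyloxy)phenyl]-2-[4-(benzyloxy)-3-methoxyphenyl]ethan-1-one
Product: 5 (Z)-1-[3,5-bis(benzyloxy)phenyl]-2-[4-(benzyloxy)-3-methoxyphenyl]ethenyl trifluoromethanesulfonate (triflate oxygen cis to the guaiacyl ring, the two aryl rings trans)
Conditions: KHMDS, THF, −78 °C; then PhNTf2, −78 °C to 0 °C
Reagents that add atoms: N-phenylbis(trifluoromethanesulfonimide), O=S(=O)(N(c1ccccc1)S(=O)(=O)C(F)(F)F)C(F)(F)F
Why: Enolate O-triflation, in which the benzyl aryl ketone should give the Z(O)-enolate that keeps the two aryl rings trans, so the leaving group ends cis to the guaiacyl ring, the geometry later carried into the benzylidene.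

Step 4
Reactants: 6 1,3-bis(benzyloxy)-5-(bromomethyl)benzene
Product: 7 diethyl {[3,5-bis(benzyloxy)phenyl]methyl}phosphonate
Conditions: P(OEt)3 (neat), 140 °C
Reagents that add atoms: triethyl phosphite, CCOP(OCC)OCC
Why: Michaelis–Arbuzov reaction of a primary benzylic bromide, driven by loss of the volatile alkyl bromide.

Step 5
Reactants: 7 diethyl {[3,5-bis(benzyloxy)phenyl]methyl}phosphonate; 8 4-(benzyloxy)-2-hydroxybenzaldehyde
Product: 9 5-(benzyloxy)-2-{(E)-2-[3,5-bis(benzyloxy)phenyl]ethenyl}phenol
Conditions: KOtBu (2.5 equiv), THF, 0 °C to rt; then aq. NH4Cl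
Reagents that add atoms: none
Why: Horner–Wadsworth–Emmons olefination, E-selective for benzylic phosphonates, in which the first equivalent of base stores the phenol as its phenoxide and work-up returns it.

Step 6
Reactants: 5 (Z)-1-[3,5-bis(benzyloxy)phenyl]-2-[4-(benzyloxy)-3-methoxyphenyl]ethenyl trifluoromethanesulfonate; 9 5-(benzyloxy)-2-{(E)-2-[3,5-bis(benzyloxy)phenyl]ethenyl}phenol
Product: 11 (1E,2S,3S)-4,6-bis(benzyloxy)-1-[4-(benzyloxy)-3-methoxybenzylidene]-2-[3,5-bis(benzyloxy)phenyl]-3-[4-(benzyloxy)-2-hydroxyphenyl]-2,3-dihydro-1H-indene, via ortho-quinone methide 10 (not isolated)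
Conditions: Pd2(dba)3 (cat.), 4-tert-butyl-2-[5-(trifluoromethyl)pyridin-2-yl]-4,5-dihydrooxazole (cat.; enantiomer chosen for the 2S,3S product), KHCO3, 3 Å MS, N,N-dimethylacetamide, 25–40 °C
Reagents that add atoms: none
Why: Proposed new method: zerovalent palladium inserts into the C–OTf bond of 5 with retention, the cationic alkenylpalladium binds the stilbene double bond of 9, and syn migratory insertion joins the alkenyl carbon (later C1) to the stilbene carbon that bears the 3,5-dioxygenated ring (C2), which leaves palladium on the benzylic carbon next to the ortho-phenol (C3); loss of the phenol proton to KHCO3 then expels zerovalent palladium and gives ortho-quinone methide 10 before β-hydride elimination can occur, and C3a of ring A adds to C3 with rearomatisation of both rings. The closest known reaction types are the enantioselective Heck alkenylation of acyclic internal alkenes with alkenyl triflates under pyridine-oxazoline ligands and the palladium-catalysed difunctionalisation of 2-alkenylphenols, in which a benzylic alkylpalladium collapses to an ortho-quinone methide that an electron-rich arene captures; new is their merger into a redox-neutral annulation on a stilbene. The single ring closes in the 5-exo-trig mode by Friedel–Crafts conjugate addition to the exocyclic C3=C bond of 10. C2 is set in the insertion by the ligand, which selects the alkene face, and C3 is set in the ring closure by C2, because the quinone methide ring takes the side of the forming five-membered ring opposite to the C2 aryl group (2,3-trans). The E geometry of the benzylidene follows from the Z geometry of 5, since oxidative addition and insertion both retain it. Cross-selectivity is inherent (only 5 has a C–OTf bond, only 9 has an alkene that can release palladium through its phenol), the orientation of the insertion is secured by the ortho-hydroxyl, which holds palladium at the proximal carbon as an oxa-π-benzyl unit, and by the greater bulk of the ortho-substituted ring, and the site of arene attack is secured because C3a is ortho and para to the two benzyloxy groups and is the only activated position that gives a five-membered ring.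

Step 7
Reactants: 11 (1E,2S,3S)-4,6-bis(benzyloxy)-1-[4-(benzyloxy)-3-methoxybenzylidene]-2-[3,5-bis(benzyloxy)phenyl]-3-[4-(benzyloxy)-2-hydroxyphenyl]-2,3-dihydro-1H-indene
Product: 12 (1E,2S,3S)-3-(2,4-dihydroxyphenyl)-2-(3,5-dihydroxyphenyl)-1-(4-hydroxy-3-methoxybenzylidene)-2,3-dihydro-1H-indene-4,6-diol
Conditions: BCl3, pentamethylbenzene, CH2Cl2, −78 °C; then H2O
Reagents that add atoms: none
Why: Lewis-acid debenzylation with a non-basic cation scavenger, in which aryl benzyl ethers should ionise far faster than the aryl methyl ether at −78 °C, the scavenger intercepts the benzyl cations, and neither the two stereocentres nor the benzylidene is touched.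

**Compound list**
1 | 4-bromo-2-methoxyphenol | COc1cc(Br)ccc1O | starting material
2 | 1-(benzyloxy)-4-bromo-2-methoxybenzene | COc1cc(Br)ccc1OCc1ccccc1 | intermediate
3 | 1-[3,5-bis(benzyloxy)phenyl]ethan-1-one | CC(=O)c1cc(OCc2ccccc2)cc(OCc2ccccc2)c1 | starting material
4 | 1-[3,5-bis(benzyloxy)phenyl]-2-[4-(benzyloxy)-3-methoxyphenyl]ethan-1-one | COc1cc(CC(=O)c2cc(OCc3ccccc3)cc(OCc3ccccc3)c2)ccc1OCc1ccccc1 | intermediate
5 | (Z)-1-[3,5-bis(benzyloxy)phenyl]-2-[4-(benzyloxy)-3-methoxyphenyl]ethenyl trifluoromethanesulfonate | COc1cc(/C=C(\OS(=O)(=O)C(F)(F)F)c2cc(OCc3ccccc3)cc(OCc3ccccc3)c2)ccc1OCc1ccccc1 | intermediate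
6 | 1,3-bis(benzyloxy)-5-(bromomethyl)benzene | BrCc1cc(OCc2ccccc2)cc(OCc2ccccc2)c1 | starting material
7 | diethyl {[3,5-bis(benzyloxy)phenyl]methyl}phosphonate | CCOP(=O)(Cc1cc(OCc2ccccc2)cc(OCc2ccccc2)c1)OCC | intermediate
8 | 4-(benzyloxy)-2-hydroxybenzaldehyde | O=Cc1ccc(OCc2ccccc2)cc1O | starting material
9 | 5-(benzyloxy)-2-{(E)-2-[3,5-bis(benzyloxy)phenyl]ethenyl}phenol | Oc1cc(OCc2ccccc2)ccc1/C=C/c1cc(OCc2ccccc2)cc(OCc2ccccc2)c1 | intermediate
10 | (6E)-3-(benzyloxy)-6-{(2S,3E)-2,3-bis[3,5-bis(benzyloxy)phenyl]-4-[4-(benzyloxy)-3-methoxyphenyl]but-3-en-1-ylidene}cyclohexa-2,4-dien-1-one (ortho-quinone methide, not isolated) | COc1cc(/C=C(/c2cc(OCc3ccccc3)cc(OCc3ccccc3)c2)[C@@H](/C=C2\C=CC(OCc3ccccc3)=CC2=O)c2cc(OCc3ccccc3)cc(OCc3ccccc3)c2)ccc1OCc1ccccc1 | intermediate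
11 | (1E,2S,3S)-4,6-bis(benzyloxy)-1-[4-(benzyloxy)-3-methoxybenzylidene]-2-[3,5-bis(benzyloxy)phenyl]-3-[4-(benzyloxy)-2-hydroxyphenyl]-2,3-dihydro-1H-indene | COc1cc(/C=C2/c3cc(OCc4ccccc4)cc(OCc4ccccc4)c3[C@H](c3ccc(OCc4ccccc4)cc3O)[C@H]2c2cc(OCc3ccccc3)cc(OCc3ccccc3)c2)ccc1OCc1ccccc1 | intermediate
12 | (1E,2S,3S)-3-(2,4-dihydroxyphenyl)-2-(3,5-dihydroxyphenyl)-1-(4-hydroxy-3-methoxybenzylidene)-2,3-dihydro-1H-indene-4,6-diol | COc1cc(/C=C2/c3cc(O)cc(O)c3[C@H](c3ccc(O)cc3O)[C@H]2c2cc(O)cc(O)c2)ccc1O | target

**Step count**
- Total steps: 7.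
- Longest linear sequence: 5 steps (steps 1, 2, 3, 6, 7; compounds 1 → 2 → 4 → 5 → 11 → 12).

**Steps most likely to fail**

Step 6 carries the most risk. Insertion into the hindered stilbene may be slow. β-Hydride elimination, or a 1,5-hydrogen shift in the quinone methide, may outrun ring closure. Face selection by the ligand may also be poor. The fallback separates bond formation from stereocontrol and uses known reaction types. It sets out from 5 and 9.
- A classical Heck alkenylation (Pd(OAc)2, PPh3, K2CO3, DMF, 90 °C), in which β-hydride elimination is now wanted, should give the achiral diene 2-{(1E,3Z)-2,3-bis[3,5-bis(benzyloxy)phenyl]-4-[4-(benzyloxy)-3-methoxyphenyl]buta-1,3-dien-1-yl}-5-(benzyloxy)phenol F1.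
- A chiral phosphoric acid (3,3'-bis(2,4,6-triisopropylphenyl)-1,1'-binaphthyl-2,2'-diyl hydrogen phosphate as the enantiomer that gives the drawn configuration of 11, toluene, 0 °C) should then protonate the 2-alkenylphenol unit of F1 at C2 to give the ion-paired ortho-quinone methide.
- Ring A should add to C3 inside the chiral ion pair. This is the known mode of acid-catalysed asymmetric arene addition to 2-alkenylphenols. Reversible protonation lets both C2 epimers drain into the trans product.
- The fallback comes back to the route at 11.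

Step 7 is next. Three processes may interfere: loss of the guaiacyl methyl ether by boron chelation once the neighbouring benzyl group has left, C-benzylation of the freed resorcinol rings, and acid-induced closure of the C2 aryl ring onto the protonated benzylidene. The fallback changes the protecting-group family so that the last step is a fluoride desilylation. It sets out from 4.
- Hydrogenolysis (H2, Pd/C, EtOAc, rt), harmless at this alkene-free stage, should give 1-(3,5-dihydroxyphenyl)-2-(4-hydroxy-3-methoxyphenyl)ethan-1-one F2.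
- TBSCl and imidazole in DMF should give the tris(tert-butyldimethylsilyl) ether of that ketone F3.
- KHMDS then PhNTf2 should give the corresponding Z-alkenyl triflate F4.
- Commercial oxyresveratrol is silylated with three equivalents of TBSCl (imidazole, DMF, 0 °C) at its three unhindered hydroxyls, the one flanked by the styryl group reacting last. This should give the tris(silyl) 2-hydroxystilbene F5.
- F4 and F5 are joined under the conditions of step 6 to give the hexakis(tert-butyldimethylsilyl) analogue of 11, F6.
- Bu4NF buffered with AcOH in THF at 0 °C brings the fallback back to the route at 12.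

Step 5 is third. Deprotonation of 8 gives a phenoxide that deactivates the aldehyde towards the phosphonate anion, so addition may stall. The fallback exchanges the roles of the partners and makes the stilbene bond by a Heck reaction. It sets out from 8.
- Wittig methylenation with excess Ph3P=CH2 (MePPh3Br, KOtBu, THF), which is routine on free salicylaldehydes, should give 5-(benzyloxy)-2-ethenylphenol F7.
- Heck arylation with commercial 1,3-bis(benzyloxy)-5-bromobenzene (Pd(OAc)2, P(o-tol)3, K2CO3, DMF, 100 °C) should give the E-stilbene.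
- The fallback comes back to the route at 9.

**Further compounds**
F1 | step 6 | 2-{(1E,3Z)-2,3-bis[3,5-bis(benzyloxy)phenyl]-4-[4-(benzyloxy)-3-methoxyphenyl]buta-1,3-dien-1-yl}-5-(benzyloxy)phenol | COc1cc(/C=C(/c2cc(OCc3ccccc3)cc(OCc3ccccc3)c2)\C(c2cc(OCc3ccccc3)cc(OCc3ccccc3)c2)=C\c2ccc(OCc3ccccc3)cc2O)ccc1OCc1ccccc1
F2 | step 7 | 1-(3,5-dihydroxyphenyl)-2-(4-hydroxy-3-methoxyphenyl)ethan-1-one | COc1cc(CC(=O)c2cc(O)cc(O)c2)ccc1O
F3 | step 7 | 1-{3,5-bis[(tert-butyldimethylsilyl)oxy]phenyl}-2-{4-[(tert-butyldimethylsilyl)oxy]-3-methoxyphenyl}ethan-1-one | COc1cc(CC(=O)c2cc(O[Si](C)(C)C(C)(C)C)cc(O[Si](C)(C)C(C)(C)C)c2)ccc1O[Si](C)(C)C(C)(C)C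
F4 | step 7 | (Z)-1-{3,5-bis[(tert-butyldimethylsilyl)oxy]phenyl}-2-{4-[(tert-butyldimethylsilyl)oxy]-3-methoxyphenyl}ethenyl trifluoromethanesulfonate | COc1cc(/C=C(\OS(=O)(=O)C(F)(F)F)c2cc(O[Si](C)(C)C(C)(C)C)cc(O[Si](C)(C)C(C)(C)C)c2)ccc1O[Si](C)(C)C(C)(C)C
F5 | step 7 | 5-[(tert-butyldimethylsilyl)oxy]-2-[(E)-2-{3,5-bis[(tert-butyldimethylsilyl)oxy]phenyl}ethenyl]phenol | Oc1cc(O[Si](C)(C)C(C)(C)C)ccc1/C=C/c1cc(O[Si](C)(C)C(C)(C)C)cc(O[Si](C)(C)C(C)(C)C)c1
F6 | step 7 | (1E,2S,3S)-hexakis(tert-butyldimethylsilyl) analogue of 11 (silyl in place of each benzyl, 2-hydroxyl of the C3 aryl ring free) | COc1cc(/C=C2/c3cc(O[Si](C)(C)C(C)(C)C)cc(O[Si](C)(C)C(C)(C)C)c3[C@H](c3ccc(O[Si](C)(C)C(C)(C)C)cc3O)[C@H]2c2cc(O[Si](C)(C)C(C)(C)C)cc(O[Si](C)(C)C(C)(C)C)c2)ccc1O[Si](C)(C)C(C)(C)C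
F7 | step 5 | 5-(benzyloxy)-2-ethenylphenol | C=Cc1ccc(OCc2ccccc2)cc1O
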